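Read in molar product per minute rather than in percent, the earlier runs hold one figure nearly constant, so I asked which setting could move it.

the same everywhere: free catalyst 92 mM

| flask | solid substrate | added ligand | remark |
|---|---|---|---|
| maple | 0.76 M | 58 mM | run made earlier |
| ash | 1.2 M | 58 mM | run made earlier |
| oak | 0.54 M | 120 mM | run made earlier |
| flask | 0.54 M | 58 mM |  |

| run | time / min | product / % |
|---|---|---|
| maple | 1.50 | 16.6 |
| maple | 3.00 | 38.0 |
| maple | 5.00 | 62.8 |
| maple | 6.00 | 75.7 |
| maple | 8.00 | 99.4 |
| maple | 10.0 | 99.3 |
| ash | 1.50 | 10.9 |
| ash | 3.00 | 23.4 |
| ash | 5.00 | 38.8 |
| ash | 6.00 | 48.4 |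
| ash | 8.00 | 64.1 |
| ash | 10.0 | 80.0 |
| oak | 2.00 | 30.8 |
| oak | 4.00 | 65.2 |
| oak | 6.00 | 99.0 |
| oak | 8.00 | 99.5 |
| oak | 10.0 | 100.0 |

(each reading ± 0.5 percentage points)

1. apparent order in free catalyst when 30 % of the solid substrate are converted (what has only dissolved counts as not reacted) (percent change of the rate of making product for one percent more free catalyst charged)
2. factor on the rate of making product when 30 % of the solid substrate are converted (what has only dissolved counts as not reacted) if free catalyst is charged twice over

- as a solid, counted per litre of solution: solid substrate
- the analysis behind the earlier runs scatters by 0.5 percentage points, standard deviation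
- at the start none of the solid substrate is in solution
- what has only dissolved of solid substrate counts as not reacted
- no earlier run changes the charge of free catalyst; that part of a forecast is a guess

I took the solid charge first. Ash, with 1.58 times the solid of maple, climbed at 0.0976 M min⁻¹, which I call the feed rate: solid turned to product per litre per minute while solid remains. Maple climbed at 0.0998 M min⁻¹, so my answer need not lean on the solid charge.

Next came the ligand. Oak, with 2.07 times the added ligand, climbed at 0.0929 M min⁻¹, a log-log slope of magnitude 0.0675.

The number that matters is the catalyst charge, and no run changed it. One end is a catalyst step, with order one and factor two; the other is a fixed supply, with order zero and factor one. My guess was that added ligand holds free catalyst roughly in proportion, which makes that slope the order in free catalyst. That places the flask near the supply end, with a doubling factor of 1.05.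

The forecast, which differs from my reckoning, gave 1 and 2: “The turnover step should therefore scale with catalyst”. The flask gave an order of 0.082 and a factor of 1.04.

    starting material + free catalyst ⇌ catalyst intermediate (K = 4.62 L mol⁻¹, k = 6.99 L mol⁻¹ s⁻¹)
    solid substrate ⇌ starting material, rate k2*(cs2 - [starting material]) while solid is left; crystals form when [starting material] > cs2 (solubility = 0.190 M, k = 0.00907 s⁻¹)
    catalyst intermediate → free catalyst + product (k = 0.955 s⁻¹)
    free catalyst + added ligand ⇌ idle complex (K = 33.8 L mol⁻¹, k = 1.05 L mol⁻¹ s⁻¹)

Over 4.00 min, my feed rate takes 72.3 % of the flask's solid, and at 4.00 min the flask still held 27.8 % of its charge as solid. In maple, my feed rate spends the charge in 7.79 min, and the reading at 8.00 min is 99.4 %. At 2.77 min in the flask, the forward step alone gave starting material a half-life of 1.9 s, far shorter than the 76.4 s in which dissolving closes half its gap to saturation. At 4.00 min, [starting material] in the flask stood at 0.0113 M, far below the saturation value of 0.19 M.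

(The earlier runs and the new flask were generated by integration for an exercise; scatter was added.)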